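The late cuts are the C4'–OH bond (back to a C3'=C4' alkene by allylic transposition), the bond from the ketone carbon to C1 of resorcinol ring C (aldehyde plus aryllithium), and the C3=C4 unsaturation (back to a chroman).
The enabling feature is ring A (C4a, C5, C6, C7, C8, C8a), a benzene with four contiguous substituents whose C8 hydroxyl stands ortho to the ether carbon C8a. C4a–C5–C6–C7 plus the C8 oxygen is a latent 2,3-dialkylfuran and C8a–C8 a latent ethynyl ether, so C8a–C4a, C8–C7 and C8–O are cut together.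
The cascade precursor is taken apart at O1–C8a (tertiary alkoxide plus trichloroethylene) and at C4–C4a and C5–CH2 (two B-alkyl Suzuki–Miyaura couplings on the furan).
In the forward direction the furan is alkylated at C3, brominated and alkylated at C2, and the tertiary alcohol is ethynylated. Gold then closes ring B and ring A in one operation, ring B is dehydrogenated, ring C is attached, and the side chain is oxidised last, after every acidic step.
C2 (R) is the carbinol carbon of (R)-(−)-linalool, and none of its four bonds is ever broken. The E C2'=C3' alkene comes from the ene reaction.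
Key step: step 5

Remark: chromene locants (O1 to C8a) are used from the precursors onward and the chain on C2 is C1'–C4'. Commercial (R)-(−)-linalool of high enantiomeric purity is assumed, since its purity is carried into the target. The descriptor stays R throughout, except in borane 7, which is formally S only because boron ranks below carbon.

Step 1
Reactants: 1 2-vinyl-1,3-dioxolane; 2 3-bromofuran
Product: 4 3-[2-(1,3-dioxolan-2-yl)ethyl]furan, via alkylborane 3 (not isolated)
Conditions: 1, 9-BBN (1.1 equiv), THF, 0 °C to rt; then 2, PdCl2(dppf) (3 mol %), 3 M aq NaOH, THF, 65 °C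
Reagents that add atoms: none
Why: Anti-Markovnikov hydroboration followed by B-alkyl Suzuki–Miyaura coupling is the standard way to place a functionalised primary alkyl chain on C3 of 3-bromofuran, and the dioxolane is inert to borane, base and palladium.

Step 2
Reactants: 4 3-[2-(1,3-dioxolan-2-yl)ethyl]furan
Product: 5 2-bromo-3-[2-(1,3-dioxolan-2-yl)ethyl]furan
Conditions: NBS (1.0 equiv), DMF, −20 to 0 °C, dark; used without storage
Reagents that add atoms: N-bromosuccinimide, O=C1CCC(=O)N1Br
Why: Electrophilic aromatic bromination of a 3-alkylfuran goes to the α-position next to the alkyl group, which is activated by both the ring oxygen and the substituent, and NBS releases no acid that could harm the acetal.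

Step 3
Reactants: 6 (R)-(−)-linalool; 5 2-bromo-3-[2-(1,3-dioxolan-2-yl)ethyl]furan
Product: 8 (3R)-1-{3-[2-(1,3-dioxolan-2-yl)ethyl]furan-2-yl}-3,7-dimethyloct-6-en-3-ol, via alkylborane 7 (not isolated)
Conditions: 6, 9-BBN (1.3 equiv), THF, 0 °C to rt; then 5, PdCl2(dppf) (5 mol %), Cs2CO3, DMF/THF/H2O, rt to 40 °C
Reagents that add atoms: none
Why: 9-BBN hydroborates the monosubstituted vinyl group far faster than the trisubstituted alkene and reacts only slowly with a tertiary hydroxyl, and the B-alkyl Suzuki–Miyaura coupling at the reactive furan C2–Br bond forms C4–C4a without touching the carbinol centre, which keeps the linalool configuration.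

Step 4
Reactants: 8 (3R)-1-{3-[2-(1,3-dioxolan-2-yl)ethyl]furan-2-yl}-3,7-dimethyloct-6-en-3-ol
Product: 11 3-[2-(1,3-dioxolan-2-yl)ethyl]-2-[(3R)-3-(ethynyloxy)-3,7-dimethyloct-6-en-1-yl]furan, via dichlorovinyl ether 9 (not isolated), via lithiated ethynyl ether 10 (not isolated)
Conditions: KH (1.5 equiv), THF, 0 °C to rt; Cl2C=CHCl (1.1 equiv), −50 °C to rt; n-BuLi (2.5 equiv), −78 to −40 °C; H2O, −78 to 0 °C; rapid filtration over Et3N-deactivated silica below 10 °C
Reagents that add atoms: trichloroethylene, ClC=C(Cl)Cl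
Why: This is the trichloroethylene route to alkynyl ethers, in which the potassium alkoxide adds to dichloroacetylene formed in situ to give the (E)-dichlorovinyl ether and n-BuLi then effects elimination and chlorine–lithium exchange; the C2–O1 bond is never broken, so the configuration is retained, and because a tertiary ethynyl ether loses ketene by a retro-ene path on warming, 11 is kept cold and used at once.

Step 5
Reactants: 11 3-[2-(1,3-dioxolan-2-yl)ethyl]-2-[(3R)-3-(ethynyloxy)-3,7-dimethyloct-6-en-1-yl]furan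
Product: 14 (2R)-5-[2-(1,3-dioxolan-2-yl)ethyl]-2-methyl-2-(4-methylpent-3-en-1-yl)-3,4-dihydro-2H-chromen-8-ol, via oxepine 12 (not isolated), via arene oxide 13 (not isolated)
Conditions: (Ph3P)AuNTf2 (3 mol %), 4 Å molecular sieves, CH2Cl2 (0.02 M), −20 °C to rt
Reagents that add atoms: none
Why: Monovalent gold binds the ethynyl ether and polarises it towards a ketene-oxonium form, furan C2 (future C4a) attacks C8a across its C2–C3 π bond to give a catalyst-bound cyclopropyl carbene, this opens with rupture of the furan C2–O bond to a dienal carbene, the aldehyde oxygen adds to the carbene carbon C8, and the resulting oxepine 12 equilibrates with the C7–C8 arene oxide 13, which aromatises to phenol 14. The closest known reaction type is the gold-catalysed furan–yne phenol synthesis, which has been run with alkynyl ethers in the tether and then delivers chromans hydroxylated next to the ring oxygen. Ring B closes 6-exo-dig through the C8a–C4a bond, and ring A closes through the 6π electrocyclisation of 12 that makes the C7–C8 bond. The product gains no stereocentre (those of 13 vanish on aromatisation), and C2, a spectator whose four bonds stay intact, keeps the R configuration. Regioselective opening of 13 is needed and is secured by the substrate, because breaking C7–O places the charge on C8a, where O1 stabilises it, and on the alkylated C5, so the oxygen remains on C8. Chemoselectivity is also needed, since the side-chain alkene can reach C8a through a six-membered transition state of its own; it rests on the higher π-nucleophilicity of the 2,3-dialkylfuran (attack at C2 leaves the charge on alkylated C3 and on the ring oxygen), on low temperature and dilution, and on the saturated C3–C4 tether, which offers no allyl ynol ether for a [3,3] shift.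

Step 6
Reactants: 14 (2R)-5-[2-(1,3-dioxolan-2-yl)ethyl]-2-methyl-2-(4-methylpent-3-en-1-yl)-3,4-dihydro-2H-chromen-8-ol
Product: 15 (2R)-5-[2-(1,3-dioxolan-2-yl)ethyl]-2-methyl-2-(4-methylpent-3-en-1-yl)-3,4-dihydro-2H-chromen-8-yl pivalate
Conditions: PivCl (1.3 equiv), Et3N (1.5 equiv), DMAP (5 mol %), CH2Cl2, 0 °C to rt
Reagents that add atoms: pivaloyl chloride, CC(C)(C)C(=O)Cl
Why: DMAP-catalysed O-acylation of a phenol is routine, and the pivalate weakens the donor power of the C8 oxygen for step 7 while, unlike an acetate, being hindered enough to outlast the aryllithium of step 10.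

Step 7
Reactants: 15 (2R)-5-[2-(1,3-dioxolan-2-yl)ethyl]-2-methyl-2-(4-methylpent-3-en-1-yl)-3,4-dihydro-2H-chromen-8-yl pivalate
Product: 16 (2R)-5-[2-(1,3-dioxolan-2-yl)ethyl]-2-methyl-2-(4-methylpent-3-en-1-yl)-2H-chromen-8-yl pivalate
Conditions: DDQ (1.5 equiv), benzene, 80 °C, dark
Reagents that add atoms: none
Why: Quinone dehydrogenation of a chroman to a 2H-chromene (hydride abstraction from C4, then proton loss from C3) is known for chromanyl esters and tolerates isolated trisubstituted alkenes; the C4 cation is stabilised by O1 through C8a whereas the rival benzylic CH2 on C5 is para only to the acylated oxygen, and holding 80 °C limits thermal oxa-6π ring opening that would erode C2.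

Step 8
Reactants: 16 (2R)-5-[2-(1,3-dioxolan-2-yl)ethyl]-2-methyl-2-(4-methylpent-3-en-1-yl)-2H-chromen-8-yl pivalate
Product: 17 (2R)-2-methyl-2-(4-methylpent-3-en-1-yl)-5-(3-oxopropyl)-2H-chromen-8-yl pivalate
Conditions: 1 M aq HCl, THF, rt
Reagents that add atoms: water, O
Why: Acid-catalysed acetal hydrolysis under these dilute conditions leaves the aryl pivalate, the chromene and the trisubstituted alkene untouched and gives the aldehyde without a separate oxidation.

Step 9
Reactants: 18 4-bromoresorcinol
Product: 19 1-bromo-2,4-bis(methoxymethoxy)benzene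
Conditions: MOMCl (2.5 equiv), i-Pr2NEt (3 equiv), CH2Cl2, 0 °C to rt
Reagents that add atoms: chloromethyl methyl ether, COCCl
Why: Base-mediated O-alkylation of both phenols gives MOM ethers that tolerate n-BuLi, cannot migrate to an ortho carbanion as silyl groups do, and can be removed before the acid-sensitive allylic alcohol exists.

Step 10
Reactants: 19 1-bromo-2,4-bis(methoxymethoxy)benzene; 17 (2R)-2-methyl-2-(4-methylpent-3-en-1-yl)-5-(3-oxopropyl)-2H-chromen-8-yl pivalate
Product: 21 (2R)-5-{3-[2,4-bis(methoxymethoxy)phenyl]-3-hydroxypropyl}-2-methyl-2-(4-methylpent-3-en-1-yl)-2H-chromen-8-yl pivalate (both carbinol epimers), via aryllithium 20 (not isolated)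
Conditions: 19 (1.3 equiv), n-BuLi (1.25 equiv), THF, −78 °C; then 17, −78 °C; AcOH in THF, −78 °C
Reagents that add atoms: none
Why: Bromine–lithium exchange followed by 1,2-addition of the aryllithium to the aldehyde is much faster at −78 °C than attack on the hindered pivalate, and the new carbinol centre is formed without control because step 11 erases it.

Step 11
Reactants: 21 (2R)-5-{3-[2,4-bis(methoxymethoxy)phenyl]-3-hydroxypropyl}-2-methyl-2-(4-methylpent-3-en-1-yl)-2H-chromen-8-yl pivalate
Product: 22 (2R)-5-{3-[2,4-bis(methoxymethoxy)phenyl]-3-oxopropyl}-2-methyl-2-(4-methylpent-3-en-1-yl)-2H-chromen-8-yl pivalate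
Conditions: Dess–Martin periodinane (1.3 equiv), CH2Cl2, 0 °C to rt
Reagents that add atoms: none
Why: Dess–Martin oxidation converts the secondary benzylic alcohol into the aryl ketone under near-neutral conditions that spare both alkenes, the MOM ethers and the ester.

Step 12
Reactants: 22 (2R)-5-{3-[2,4-bis(methoxymethoxy)phenyl]-3-oxopropyl}-2-methyl-2-(4-methylpent-3-en-1-yl)-2H-chromen-8-yl pivalate
Product: 23 (2R)-5-[3-(2,4-dihydroxyphenyl)-3-oxopropyl]-2-methyl-2-(4-methylpent-3-en-1-yl)-2H-chromen-8-yl pivalate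
Conditions: HCl (1.25 M in MeOH), THF, rt to 40 °C
Reagents that add atoms: none
Why: Acid-catalysed methanolysis of phenolic MOM ethers is routine on chromene-bearing and prenylated chalcone-type ketones, the hindered pivalate resists it, and the step is placed here because no tertiary allylic alcohol is present yet.

Step 13
Reactants: 23 (2R)-5-[3-(2,4-dihydroxyphenyl)-3-oxopropyl]-2-methyl-2-(4-methylpent-3-en-1-yl)-2H-chromen-8-yl pivalate
Product: 25 (2R)-5-[3-(2,4-dihydroxyphenyl)-3-oxopropyl]-2-[(2E)-4-hydroxy-4-methylpent-2-en-1-yl]-2-methyl-2H-chromen-8-yl pivalate, via allylic hydroperoxide 24 (not isolated)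
Conditions: O2 (1 atm), tetraphenylporphyrin (1 mol %), CH2Cl2, 0 °C, LED above 500 nm; then PPh3 (1.2 equiv), 0 °C to rt
Reagents that add atoms: dioxygen, O=O
Why: In the Schenck ene reaction singlet oxygen attacks the trisubstituted alkene in preference to the hindered styrene-type C3=C4 bond and the acyl-deactivated or acylated phenols, binds at C4' while taking a hydrogen from C2' suprafacially so that the double bond moves to C2'=C3' with E geometry, the isomer from methyl hydrogen abstraction being an expected co-product removed after the PPh3 reduction; long-wavelength light leaves the chromene unexcited, so C2 is not scrambled by photochemical ring opening.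

Step 14
Reactants: 25 (2R)-5-[3-(2,4-dihydroxyphenyl)-3-oxopropyl]-2-[(2E)-4-hydroxy-4-methylpent-2-en-1-yl]-2-methyl-2H-chromen-8-yl pivalate
Product: 26 1-(2,4-dihydroxyphenyl)-3-{(2R)-8-hydroxy-2-[(2E)-4-hydroxy-4-methylpent-2-en-1-yl]-2-methyl-2H-chromen-5-yl}propan-1-one (CNP0311864.1)
Conditions: K2CO3 (4 equiv), MeOH, argon, 0 °C to rt; then AcOH to pH 6, 0 °C
Reagents that add atoms: none
Why: Base-mediated methanolysis of the aryl ester frees the C8 phenol without any acid strong enough to ionise the tertiary allylic alcohol or open the chromene, and exclusion of air protects the electron-rich phenoxide.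

Compound list
1 | 2-vinyl-1,3-dioxolane | C=CC1OCCO1 | starting material
2 | 3-bromofuran | Brc1ccoc1 | starting material
3 | 9-[2-(1,3-dioxolan-2-yl)ethyl]-9-borabicyclo[3.3.1]nonane | C1COC(CCB2C3CCCC2CCC3)O1 | intermediate
4 | 3-[2-(1,3-dioxolan-2-yl)ethyl]furan | C1COC(CCc2ccoc2)O1 | intermediate
5 | 2-bromo-3-[2-(1,3-dioxolan-2-yl)ethyl]furan | Brc1occc1CCC2OCCO2 | intermediate
6 | (R)-(−)-linalool, (3R)-3,7-dimethylocta-1,6-dien-3-ol | CC(C)=CCC[C@](O)(C)C=C | starting material
7 | (3S)-1-(9-borabicyclo[3.3.1]nonan-9-yl)-3,7-dimethyloct-6-en-3-ol (same spatial arrangement as 6) | CC(C)=CCC[C@](O)(C)CCB1C2CCCC1CCC2 | intermediate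
8 | (3R)-1-{3-[2-(1,3-dioxolan-2-yl)ethyl]furan-2-yl}-3,7-dimethyloct-6-en-3-ol | CC(C)=CCC[C@](O)(C)CCc1occc1CCC2OCCO2 | intermediate
9 | 2-[(3R)-3-{[(E)-1,2-dichloroethenyl]oxy}-3,7-dimethyloct-6-en-1-yl]-3-[2-(1,3-dioxolan-2-yl)ethyl]furan | CC(C)=CCC[C@](O/C(Cl)=C\Cl)(C)CCc1occc1CCC2OCCO2 | intermediate
10 | 2-[(3R)-3-(lithioethynyloxy)-3,7-dimethyloct-6-en-1-yl]-3-[2-(1,3-dioxolan-2-yl)ethyl]furan | CC(C)=CCC[C@](OC#C[Li])(C)CCc1occc1CCC2OCCO2 | intermediate
11 | 3-[2-(1,3-dioxolan-2-yl)ethyl]-2-[(3R)-3-(ethynyloxy)-3,7-dimethyloct-6-en-1-yl]furan | CC(C)=CCC[C@](OC#C)(C)CCc1occc1CCC2OCCO2 | intermediate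
12 | oxepine tautomer, (2R)-pyran fused at C4a–C8a to the ring O–C8=C8a–C4a=C5–C6=C7, substituents as in 14 | CC(C)=CCC[C@]1(C)CCC2=C(CCC3OCCO3)C=COC=C2O1 | intermediate
13 | C7–C8 arene oxide of ring A, (2R), epoxide on either face, double bonds C8a=C4a and C5=C6 | CC(C)=CCC[C@]1(C)CCC2=C(O1)C3OC3C=C2CCC4OCCO4 | intermediate
14 | (2R)-5-[2-(1,3-dioxolan-2-yl)ethyl]-2-methyl-2-(4-methylpent-3-en-1-yl)-3,4-dihydro-2H-chromen-8-ol | CC(C)=CCC[C@]1(C)CCc2c(CCC3OCCO3)ccc(O)c2O1 | intermediate
15 | (2R)-5-[2-(1,3-dioxolan-2-yl)ethyl]-2-methyl-2-(4-methylpent-3-en-1-yl)-3,4-dihydro-2H-chromen-8-yl pivalate | CC(C)=CCC[C@]1(C)CCc2c(CCC3OCCO3)ccc(OC(=O)C(C)(C)C)c2O1 | intermediate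
16 | (2R)-5-[2-(1,3-dioxolan-2-yl)ethyl]-2-methyl-2-(4-methylpent-3-en-1-yl)-2H-chromen-8-yl pivalate | CC(C)=CCC[C@]1(C)C=Cc2c(CCC3OCCO3)ccc(OC(=O)C(C)(C)C)c2O1 | intermediate
17 | (2R)-2-methyl-2-(4-methylpent-3-en-1-yl)-5-(3-oxopropyl)-2H-chromen-8-yl pivalate | CC(C)=CCC[C@]1(C)C=Cc2c(CCC=O)ccc(OC(=O)C(C)(C)C)c2O1 | intermediate
18 | 4-bromoresorcinol | Oc1ccc(Br)c(O)c1 | starting material
19 | 1-bromo-2,4-bis(methoxymethoxy)benzene | COCOc1ccc(Br)c(OCOC)c1 | intermediate
20 | 2,4-bis(methoxymethoxy)phenyllithium | COCOc1ccc([Li])c(OCOC)c1 | intermediate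
21 | (2R)-5-{3-[2,4-bis(methoxymethoxy)phenyl]-3-hydroxypropyl}-2-methyl-2-(4-methylpent-3-en-1-yl)-2H-chromen-8-yl pivalate, both carbinol epimers | CC(C)=CCC[C@]1(C)C=Cc2c(CCC(O)c3ccc(OCOC)cc3OCOC)ccc(OC(=O)C(C)(C)C)c2O1 | intermediate
22 | (2R)-5-{3-[2,4-bis(methoxymethoxy)phenyl]-3-oxopropyl}-2-methyl-2-(4-methylpent-3-en-1-yl)-2H-chromen-8-yl pivalate | CC(C)=CCC[C@]1(C)C=Cc2c(CCC(=O)c3ccc(OCOC)cc3OCOC)ccc(OC(=O)C(C)(C)C)c2O1 | intermediate
23 | (2R)-5-[3-(2,4-dihydroxyphenyl)-3-oxopropyl]-2-methyl-2-(4-methylpent-3-en-1-yl)-2H-chromen-8-yl pivalate | CC(C)=CCC[C@]1(C)C=Cc2c(CCC(=O)c3ccc(O)cc3O)ccc(OC(=O)C(C)(C)C)c2O1 | intermediate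
24 | (2R)-5-[3-(2,4-dihydroxyphenyl)-3-oxopropyl]-2-[(2E)-4-hydroperoxy-4-methylpent-2-en-1-yl]-2-methyl-2H-chromen-8-yl pivalate | CC(C)(OO)/C=C/C[C@]1(C)C=Cc2c(CCC(=O)c3ccc(O)cc3O)ccc(OC(=O)C(C)(C)C)c2O1 | intermediate
25 | (2R)-5-[3-(2,4-dihydroxyphenyl)-3-oxopropyl]-2-[(2E)-4-hydroxy-4-methylpent-2-en-1-yl]-2-methyl-2H-chromen-8-yl pivalate | CC(C)(O)/C=C/C[C@]1(C)C=Cc2c(CCC(=O)c3ccc(O)cc3O)ccc(OC(=O)C(C)(C)C)c2O1 | intermediate
26 | 1-(2,4-dihydroxyphenyl)-3-{(2R)-8-hydroxy-2-[(2E)-4-hydroxy-4-methylpent-2-en-1-yl]-2-methyl-2H-chromen-5-yl}propan-1-one | CC(C)(O)/C=C/C[C@]1(C)C=Cc2c(CCC(=O)c3ccc(O)cc3O)ccc(O)c2O1 | target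

Total step count: 14.
Longest linear sequence: 13 steps (steps 1–8 and 10–14, from 1 and 2). Step 9 is the only branch.

Steps most likely to fail

Step 5. The gold-activated ethynyl ether may be intercepted by the trisubstituted side-chain alkene, whose closure has the same ring size as the furan attack. The tertiary C2–O1 bond may also ionise before cyclisation.
- The fallback sets out from 8 and comes back at 14. It swaps the nucleophilic alkene for a much weaker one during the cascade and restores it afterwards.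
- Ethenolysis of 8 (ethylene, second-generation Hoveyda–Grubbs catalyst RuCl2(=CH-2-(i-PrO)C6H4)(SIMes), toluene, 40 °C) should give the terminal-alkene alcohol F1.
- The procedure of step 4 converts it into ethynyl ether F2.
- The conditions of step 5 should turn this into butenyl chromanol F3, because a monosubstituted alkene is a far poorer π-nucleophile than the furan.
- Cross metathesis of F3 with 2-methylbut-2-ene (second-generation Grubbs catalyst RuCl2(=CHPh)(PCy3)(SIMes), 40 °C) rebuilds the 4-methylpent-3-enyl chain and gives 14.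

Step 4. Capture of the hindered tertiary alkoxide by dichloroacetylene may be sluggish, and ketene may be lost by a retro-ene path during the long warm phase of the one-pot sequence.
- The fallback sets out from 8 and comes back at 10, which is quenched to 11 as before. It builds the alkyne one carbon at a time instead of from a C2 reagent.
- Formylation of 8 (acetic formic anhydride, pyridine, DMAP, CH2Cl2, 0 °C) gives formate F4.
- Corey–Fuchs-type dibromoolefination of the formyl group (CBr4, PPh3, Zn, CH2Cl2, 0 °C) gives 1,1-dibromovinyl ether F5.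
- n-BuLi (2.2 equiv, THF, −78 °C) converts F5 into 10 entirely at low temperature. The dried cold solution of 11 can then be passed straight into step 5.

Step 13. Hydrogen abstraction may be poorly regioselective (methyl versus C2' methylene), which diverts material to the secondary allylic isomer. Slow oxidation of the chromene on prolonged irradiation is a further risk.
- The fallback sets out from 23 and comes back at 25. It replaces the ene reaction by a regiospecific epoxide-to-allylic-alcohol transposition.
- mCPBA (1.0 equiv, NaHCO3, CH2Cl2, −20 °C) epoxidises the more electron-rich and less hindered trisubstituted alkene to side-chain epoxide F6.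
- Na[PhSeB(OEt)3] (from (PhSe)2 and NaBH4 in EtOH, excess to allow for the phenols) opens it at the secondary carbon C3' to β-hydroxy selenide F7.
- H2O2 (THF, 0 °C to rt) gives selenoxide F8. Its syn elimination can only run towards C2', because C4' bears no hydrogen, and it gives the E allylic alcohol 25.
- Any pivalate lost in the basic opening only anticipates step 14.

Further compounds
F1 | step 5 | (3R)-1-{3-[2-(1,3-dioxolan-2-yl)ethyl]furan-2-yl}-3-methylhept-6-en-3-ol | C=CCC[C@](O)(C)CCc1occc1CCC2OCCO2
F2 | step 5 | 3-[2-(1,3-dioxolan-2-yl)ethyl]-2-[(3R)-3-(ethynyloxy)-3-methylhept-6-en-1-yl]furan | C=CCC[C@](OC#C)(C)CCc1occc1CCC2OCCO2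
F3 | step 5 | (2R)-2-(but-3-en-1-yl)-5-[2-(1,3-dioxolan-2-yl)ethyl]-2-methyl-3,4-dihydro-2H-chromen-8-ol | C=CCC[C@]1(C)CCc2c(CCC3OCCO3)ccc(O)c2O1
F4 | step 4 | (3R)-1-{3-[2-(1,3-dioxolan-2-yl)ethyl]furan-2-yl}-3,7-dimethyloct-6-en-3-yl formate | CC(C)=CCC[C@](OC=O)(C)CCc1occc1CCC2OCCO2
F5 | step 4 | 2-[(3R)-3-(2,2-dibromoethenyloxy)-3,7-dimethyloct-6-en-1-yl]-3-[2-(1,3-dioxolan-2-yl)ethyl]furan | CC(C)=CCC[C@](OC=C(Br)Br)(C)CCc1occc1CCC2OCCO2
F6 | step 13 | (2R)-5-[3-(2,4-dihydroxyphenyl)-3-oxopropyl]-2-[2-(3,3-dimethyloxiran-2-yl)ethyl]-2-methyl-2H-chromen-8-yl pivalate, both epoxide epimers | CC1(C)OC1CC[C@]2(C)C=Cc3c(CCC(=O)c4ccc(O)cc4O)ccc(OC(=O)C(C)(C)C)c3O2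
F7 | step 13 | (2R)-5-[3-(2,4-dihydroxyphenyl)-3-oxopropyl]-2-[4-hydroxy-4-methyl-3-(phenylselanyl)pentyl]-2-methyl-2H-chromen-8-yl pivalate, both C3' epimers | CC(C)(O)C([Se]c1ccccc1)CC[C@]2(C)C=Cc3c(CCC(=O)c4ccc(O)cc4O)ccc(OC(=O)C(C)(C)C)c3O2
F8 | step 13 | (2R)-5-[3-(2,4-dihydroxyphenyl)-3-oxopropyl]-2-[4-hydroxy-4-methyl-3-(phenylseleninyl)pentyl]-2-methyl-2H-chromen-8-yl pivalate | CC(C)(O)C([Se](=O)c1ccccc1)CC[C@]2(C)C=Cc3c(CCC(=O)c4ccc(O)cc4O)ccc(OC(=O)C(C)(C)C)c3O2
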